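(The readings were generated by integration with constants of no real substance.)

Amounts first: in the delta run, which is this very flask followed so far, 21.5% of the substrate charged stands as target after 15.0 h, while the isomer of the product reads 0.6% against a scatter of 0.5 percentage points.

- delta: substrate 2 M; gas 150 mM (held); the very flask that is asked about, followed so far
- flask: substrate 2.0 M; gas 150 mM (held); time 2.0 d

delta run (percent of the substrate charged)

| time / h | target / % | isomer of the product / % |
|---|---|---|
| 2.50 | 3.4 | 0.1 |
| 5.00 | 7.6 | 0 |
| 8.00 | 12.8 | 0 |
| 10.0 | 15.9 | 0.9 |
| 12.0 | 18.7 | 0.8 |
| 15.0 | 21.5 | 0.6 |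

(each reading ± 0.5 percentage points)

- at the start none of the gas is in solution

* share of target in target plus isomer of the product at 1.0 h
* share of target in target plus isomer of the product at 8.0 h
* share of target in target plus isomer of the product at 2.0 d
* which of target and isomer of the product there is more of at 2.0 d

One isomer reading says little, so I build the flask up a step at a time and add the readings together. With the main step by itself, substrate and gas giving target, the share of target is 100 percent. Now I add a second step beside it, making the isomer of the product from the same substrate, and reckon:

s = Σ c(isomer of the product) / Σ c(target) = 0.0300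

share = 1 / (1 + s) = 97.1%

This s, the isomer of the product read per target in the delta run, a selectivity factor, is what I carry. While the two steps run side by side at a fixed ratio, s stands still, and so does the share; that is kinetic control.

Then comes the rest. Target gains 8.3 points in the 5.00 h up to 10.0 h, but 2.8 points in the last 3.00 h, which is less per hour. If that slowing is target going back while the isomer of the product keeps coming, s climbs and the share falls, and control passes to thermodynamics. So I commit to 97.1% at 1.0 h and 8.0 h, something lower at 2.0 d, with target still ahead.

The forecast gives 98.5% (93% to 100%), 97.5% (93% to 100%) and 90% (78% to 98%), with target ahead. Its early figures stand above my 97.1%. Of its two readings of the isomer it says: “The data cannot separate these”.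

The flask gives 98.2%, 97.9% and 95.9%, with target ahead, 42.3% against 1.79%.

    substrate + reagent ⇌ target (K = 6.10 L mol⁻¹, k = 7.10 × 10⁻⁵ L mol⁻¹ s⁻¹)
    substrate → decomposition product (k = 9.10 × 10⁻⁹ s⁻¹)
    substrate + reagent ⇌ isomer of the product (K = 550 L mol⁻¹, k = 1.30 × 10⁻⁶ L mol⁻¹ s⁻¹)
    gas ⇌ reagent, rate k4*(csat - [reagent]) (kL = 1.70 × 10⁻⁴ s⁻¹)

At 2.0 d this flask holds s = 0.0423. The neighbour flask has 0.50 M of substrate, a quarter of the charge, with gas and time held. Put into the share line, my s of 0.0300, a reading from the delta run, gives 97.1% for that neighbour flask. At 2.0 d the neighbour flask ends with target at 45.1% and the isomer of the product at 2.01%, which is s = 0.0446 and a share of 95.7%.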